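I started with the gap. In the midnight flask, which is the flask asked about, G counted solid, so whatever G and Q left unaccounted for stood dissolved: 6.80 % at 2.00 h, 9.00 % at 3.00 h, 10.9 % at 5.00 h.

- midnight: G 0.015 M; Z 1.5 µM; the very flask that is asked about, followed so far
- flask: G 0.015 M; Z 1.5 µM; time 25 h

midnight run (percent of the G charged)

| time / h | Q / % | G / % |
|---|---|---|
| 0.417 | 0.1 | 97.5 |
| 0.667 | 0.5 | 96.7 |
| 1.00 | 1.0 | 94.7 |
| 2.00 | 3.0 | 90.2 |
| 3.00 | 5.2 | 85.8 |
| 5.00 | 10.7 | 78.4 |

(readings scatter by 0.3 percentage points)

- given per volume of solution although it is solid: G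
- at the start none of G is in solution

1. the Q standing at 25 h, as a percentage of the G charged
2. the change that raises the amount of Q at 25 h, in percent of the G charged most ("none" if none brings more than 2 percentage points) (Saturday's / Sunday's / Tuesday's / none)
3. amount of Q at 25 h, in percent of the G charged, after Sunday's

- Saturday's: doubling the solubility of G, all else as stated
- Sunday's: doubling the amount of Z, all else as stated
- Tuesday's: doubling the dissolution coefficient of G, all else as stated

Hourly Q over mean dissolved G gave 0.278 h⁻¹ in the earlier span and 0.276 h⁻¹ in the later one. I froze this hourly Q per dissolved G and called it the clearing constant, a pseudo-first-order constant as read.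

With dissolved G held at 10.9 %, the remaining 20.0 h gave Q of 71.0 %. My objection was that dissolved G was still climbing, from 9.00 %, so I suspected that figure of running low. The pool stops growing where hourly Q meets the solid's loss, so I froze that loss instead, 0.0370 h⁻¹ of the charge, and got 84.7 %. I suspected that one of running high, since the loss had slowed from 0.0440 h⁻¹. I committed to their mean, 77.8 %.

The forecast stood lower than mine: 71 % (62 % to 78 %), with Sunday's best at 96 % (86 % to 100 %), on “a quasi-steady dissolved level of about 13%”.

The flask gave 56.6 %, and Sunday's gave 78.6 %.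

    E + Z → Q + Z, rate k1*[E]*[Z]/(1 + ([E]/Km1) + ([Q]/Kp1)) (1.48 mM, 6.25 mM, k = 3.82 × 10⁵ L mol⁻¹ h⁻¹)
    G ⇌ E, rate k2*(cs2 - [E]) while solid is left; crystals form when [E] > cs2 (solubility = 5.10 mM, k = 0.159 h⁻¹)
    Z + Q → J (k = 3.62 L mol⁻¹ h⁻¹)

At 25.0 h, 32.5 % of the Z charged stood as J. Over the second half of the run, Q gained 0.0214 h⁻¹ of the charge hourly on a mean E of 18.1 %, so the clearing constant read 0.118 h⁻¹, less than the frozen 0.276 h⁻¹. For the neighbour flask charged with 3.8 × 10⁻⁷ M of Z, I scaled the constant to 0.0700 h⁻¹. Taking mean E as half of its final 28.0 %, this gave 24.5 % over 25 h, and that neighbour held 21.1 %.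

(The readings were generated by integration for an exercise, noise included.)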